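**Plan**
- Retrosynthesis: the two O–Si bonds are cut first, then the C3–C4 bond of ring C (ketone carbon to CH2). This leads back to an achiral 2-(1-arylvinyloxy)benzaldehyde that is an isomer of the protected flavanone. Next come the enol ether O–C2 bond, the O–CH3 bond and the two aryl–prenyl bonds.
- Enabling feature: C4 sits on ring A carbon C4a, directly beside C8a, which carries the ring oxygen O1. C4 can therefore be carried as a formyl group and C2=C3 as a 1,1-disubstituted enol ether hung on O1. The ring A precursor, 2,6-dihydroxy-4-methoxy-3,5-diprenylbenzaldehyde, is symmetric, so either phenol can become O1 and the other becomes the 5-OH.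
- Forward: ring A is dressed first (double C-prenylation of 2,4,6-trihydroxybenzaldehyde, then 4-O-methylation). The ring B unit is attached through oxygen (Mitsunobu etherification with a bromohydrin, then dehydrobromination to the enol ether). Ring C is closed last by C–C bond formation.
- Stereochemistry: C2 is the only stereocenter. It is created in the ring closure by a chiral rhodium bisphosphine catalyst (hydride to the Re face of the enol ether carbon) and is shielded from base in the final buffered desilylation.

Key step: step 6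

Remark: the SMILES is read as the 2S flavanone (the configuration of the natural 2S-flavanones).
The enantiomer of DTBM-SEGPHOS in step 6 is chosen so that hydride is delivered to the Re face of the enol ether carbon.

Step 1
Reactants: 1 2,4,6-trihydroxybenzaldehyde; 2 prenyl bromide (1-bromo-3-methylbut-2-ene, 2.2 equiv)
Product: 4 2,4,6-trihydroxy-3,5-bis(3-methylbut-2-en-1-yl)benzaldehyde, via monoprenyl aldehyde 3 (not isolated)
Conditions: KOH (10% aq), 0 °C to rt
Reagents that add atoms: none
Why: C-prenylation of an acylphloroglucinol phenolate, whose ring carbons are alkylated by the allylic bromide in water, while the formyl group blocks the third ring carbon so that only the two wanted positions are open.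

Step 2
Reactants: 4 2,4,6-trihydroxy-3,5-bis(3-methylbut-2-en-1-yl)benzaldehyde
Product: 5 2,6-dihydroxy-4-methoxy-3,5-bis(3-methylbut-2-en-1-yl)benzaldehyde
Conditions: MeI (1.05 equiv), K2CO3 (1.0 equiv), acetone, 0 °C to rt
Reagents that add atoms: iodomethane, CI
Why: Williamson O-methylation, in which the 4-OH (para to the formyl group, most acidic, not hydrogen-bonded to the carbonyl oxygen) should react in preference to the 2- and 6-OH when one equivalent of base is used.

Step 3
Reactants: 6 tert-butyldimethyl(4-vinylphenoxy)silane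
Product: 7 rac-2-bromo-1-[4-(tert-butyldimethylsilyloxy)phenyl]ethan-1-ol
Conditions: NBS, acetone/H2O (4:1), 0 °C
Reagents that add atoms: N-bromosuccinimide, O=C1CCC(=O)N1Br; water, O
Why: Bromohydrin formation, in which water opens the bromonium ion at the benzylic carbon; the carbinol center forms racemic, which is of no consequence because it is flattened in step 5.

Step 4
Reactants: 5 2,6-dihydroxy-4-methoxy-3,5-bis(3-methylbut-2-en-1-yl)benzaldehyde; 7 rac-2-bromo-1-[4-(tert-butyldimethylsilyloxy)phenyl]ethan-1-ol
Product: 8 rac-2-{2-bromo-1-[4-(tert-butyldimethylsilyloxy)phenyl]ethoxy}-6-hydroxy-4-methoxy-3,5-bis(3-methylbut-2-en-1-yl)benzaldehyde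
Conditions: PPh3, DIAD, THF, 0 °C to rt
Reagents that add atoms: none
Why: Mitsunobu etherification, for which the formyl-activated phenol is acidic enough, and which should stop at the monoether because the remaining phenol is then chelated to the carbonyl and hindered; the benzylic center stays racemic.

Step 5
Reactants: 8 rac-2-{2-bromo-1-[4-(tert-butyldimethylsilyloxy)phenyl]ethoxy}-6-hydroxy-4-methoxy-3,5-bis(3-methylbut-2-en-1-yl)benzaldehyde
Product: 10 2-(tert-butyldimethylsilyloxy)-6-({1-[4-(tert-butyldimethylsilyloxy)phenyl]ethenyl}oxy)-4-methoxy-3,5-bis(3-methylbut-2-en-1-yl)benzaldehyde, via potassium phenolate of the enol ether 9 (not isolated)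
Conditions: KOtBu (2.2 equiv), THF, −20 to 0 °C; then TBSCl, DMF, 0 °C to rt
Reagents that add atoms: tert-butyldimethylsilyl chloride, CC(C)(C)[Si](C)(C)Cl
Why: E2 dehydrobromination of a beta-bromo ether to the enol ether, helped by the phenolate formed first (it makes the aryloxy group a poor leaving group, so HBr is lost and not the phenol), followed by O-silylation of that phenolate in the same flask; the benzylic stereocenter of 8 is erased.

Step 6
Reactants: 10 2-(tert-butyldimethylsilyloxy)-6-({1-[4-(tert-butyldimethylsilyloxy)phenyl]ethenyl}oxy)-4-methoxy-3,5-bis(3-methylbut-2-en-1-yl)benzaldehyde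
Product: 11 (2S)-5-(tert-butyldimethylsilyloxy)-2-[4-(tert-butyldimethylsilyloxy)phenyl]-7-methoxy-6,8-bis(3-methylbut-2-en-1-yl)-2,3-dihydro-4H-chromen-4-one
Conditions: [Rh(cod)Cl]2 (2.5 mol%), DTBM-SEGPHOS (5 mol%, the enantiomer that gives (2S)-11), NaB[3,5-(CF3)2C6H3]4 (5 mol%), 1,4-dioxane, 60 °C
Reagents that add atoms: none
Why: Proposed new method: a cationic monovalent rhodium bisphosphine complex should add oxidatively into the formyl C–H bond of 10, the 1,1-disubstituted enol ether should then insert into the Rh–H bond with hydride going to the aryl- and oxygen-bearing carbon (future C2) and rhodium to the terminal CH2 (future C3), and C–C reductive elimination from the seven-membered acyl alkyl metallacycle of trivalent rhodium should form the C3–C4 bond and release the chroman-4-one. The closest known reaction type is the enantioselective rhodium-catalysed intramolecular hydroacylation of 1,1-disubstituted alkenes in ortho-allylbenzaldehydes (to 3-substituted tetralones) and of N-vinyl heteroaryl carboxaldehydes; here the tether atom is oxygen and the alkene is an alpha-aryl enol ether. Ring C is closed in a formal 6-endo-trig mode, the acyl carbon bonding to the terminal alkene carbon so that both alkene carbons end inside the ring. The only new stereocenter, C2, is set by the chiral bisphosphine on rhodium, which selects the enantiotopic face of the enol ether in the hydride insertion: hydride delivery to the Re face of C2 (priorities O > aryl > CH2) gives 2S. The step needs endo over exo regioselectivity and chemoselectivity over the two prenyl alkenes; the first is secured because rhodium on C2 would be a tertiary alkyl whose reductive elimination to a quaternary benzofuran-3-one is disfavoured, the second because the trisubstituted prenyl alkenes sit meta to the formyl group and cannot reach the acyl rhodium hydride. The silyl ether on the second ortho oxygen keeps that oxygen from holding rhodium as a phenoxide chelate on the side away from the alkene.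

Step 7
Reactants: 11 (2S)-5-(tert-butyldimethylsilyloxy)-2-[4-(tert-butyldimethylsilyloxy)phenyl]-7-methoxy-6,8-bis(3-methylbut-2-en-1-yl)-2,3-dihydro-4H-chromen-4-one
Product: 12 (2S)-5-hydroxy-2-(4-hydroxyphenyl)-7-methoxy-6,8-bis(3-methylbut-2-en-1-yl)-2,3-dihydro-4H-chromen-4-one
Conditions: TBAF (2.2 equiv), AcOH (2.5 equiv), THF, 0 °C
Reagents that add atoms: none
Why: Fluoride-induced desilylation of both aryl silyl ethers, buffered with acetic acid so that the flavanone is not opened to the chalcone by base and C2 keeps its configuration.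

**Compound list**
1 | 2,4,6-trihydroxybenzaldehyde | O=Cc1c(O)cc(O)cc1O | starting material
2 | prenyl bromide (1-bromo-3-methylbut-2-ene) | CC(C)=CCBr | starting material
3 | 2,4,6-trihydroxy-3-(3-methylbut-2-en-1-yl)benzaldehyde (not isolated) | O=Cc1c(O)cc(O)c(CC=C(C)C)c1O | intermediate
4 | 2,4,6-trihydroxy-3,5-bis(3-methylbut-2-en-1-yl)benzaldehyde | O=Cc1c(O)c(CC=C(C)C)c(O)c(CC=C(C)C)c1O | intermediate
5 | 2,6-dihydroxy-4-methoxy-3,5-bis(3-methylbut-2-en-1-yl)benzaldehyde | O=Cc1c(O)c(CC=C(C)C)c(OC)c(CC=C(C)C)c1O | intermediate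
6 | tert-butyldimethyl(4-vinylphenoxy)silane | C=Cc1ccc(O[Si](C)(C)C(C)(C)C)cc1 | starting material
7 | rac-2-bromo-1-[4-(tert-butyldimethylsilyloxy)phenyl]ethan-1-ol | OC(CBr)c1ccc(O[Si](C)(C)C(C)(C)C)cc1 | intermediate
8 | rac-2-{2-bromo-1-[4-(tert-butyldimethylsilyloxy)phenyl]ethoxy}-6-hydroxy-4-methoxy-3,5-bis(3-methylbut-2-en-1-yl)benzaldehyde | O=Cc1c(O)c(CC=C(C)C)c(OC)c(CC=C(C)C)c1OC(CBr)c1ccc(O[Si](C)(C)C(C)(C)C)cc1 | intermediate
9 | potassium 2-formyl-5-methoxy-4,6-bis(3-methylbut-2-en-1-yl)-3-({1-[4-(tert-butyldimethylsilyloxy)phenyl]ethenyl}oxy)phenolate (not isolated) | [K+].[O-]c1c(CC=C(C)C)c(OC)c(CC=C(C)C)c(OC(=C)c2ccc(O[Si](C)(C)C(C)(C)C)cc2)c1C=O | intermediate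
10 | 2-(tert-butyldimethylsilyloxy)-6-({1-[4-(tert-butyldimethylsilyloxy)phenyl]ethenyl}oxy)-4-methoxy-3,5-bis(3-methylbut-2-en-1-yl)benzaldehyde | O=Cc1c(O[Si](C)(C)C(C)(C)C)c(CC=C(C)C)c(OC)c(CC=C(C)C)c1OC(=C)c1ccc(O[Si](C)(C)C(C)(C)C)cc1 | intermediate
11 | (2S)-5-(tert-butyldimethylsilyloxy)-2-[4-(tert-butyldimethylsilyloxy)phenyl]-7-methoxy-6,8-bis(3-methylbut-2-en-1-yl)-2,3-dihydro-4H-chromen-4-one | COc1c(CC=C(C)C)c(O[Si](C)(C)C(C)(C)C)c2c(c1CC=C(C)C)O[C@H](c1ccc(O[Si](C)(C)C(C)(C)C)cc1)CC2=O | intermediate
12 | (2S)-5-hydroxy-2-(4-hydroxyphenyl)-7-methoxy-6,8-bis(3-methylbut-2-en-1-yl)-2,3-dihydro-4H-chromen-4-one | COc1c(CC=C(C)C)c(O)c2c(c1CC=C(C)C)O[C@H](c1ccc(O)cc1)CC2=O | target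

**Totals**
Total step count: 7. Longest linear sequence: 6 steps (steps 1, 2, 4, 5, 6, 7 from 2,4,6-trihydroxybenzaldehyde); step 3 is a one-step side branch.

**Steps most likely to fail**

Step 6 (ring closure by hydroacylation). The risks are hydride insertion in the exo sense leading to the five-membered ketone, decarbonylation of the hindered acyl rhodium hydride, and poor facial selectivity. The fallback builds ring C in another order with known reactions and sets C2 by asymmetric conjugate arylation. It sets out from 5 and comes back at 11.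
- Excess ethynylmagnesium bromide (THF, 0 °C to rt) should add to the aldehyde and give the propargylic alcohol 2-(1-hydroxyprop-2-yn-1-yl)-5-methoxy-4,6-bis(3-methylbut-2-en-1-yl)benzene-1,3-diol F1.
- MnO2 in CH2Cl2 should oxidise it to the ynone 1-[2,6-dihydroxy-4-methoxy-3,5-bis(3-methylbut-2-en-1-yl)phenyl]prop-2-yn-1-one F2.
- Et2NH in EtOH should add to the ynone, and the resulting enaminone should close by attack of a phenol with loss of the amine to give 5-hydroxy-7-methoxy-6,8-bis(3-methylbut-2-en-1-yl)-4H-chromen-4-one F3.
- TBSCl and imidazole in DMF should give the silyl ether 5-(tert-butyldimethylsilyloxy)-7-methoxy-6,8-bis(3-methylbut-2-en-1-yl)-4H-chromen-4-one F4.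
- Asymmetric 1,4-addition of commercial 4-(tert-butyldimethylsilyloxy)phenylboronic acid to F4 should give 11. The catalyst is Pd(OCOCF3)2 with the enantiomer of the t-BuPyOx ligand that leads to the 2S series (NH4PF6, H2O, 1,2-dichloroethane, 60 °C). The route is rejoined before step 7.

Step 1 (double C-prenylation). The risks are competing O-alkylation, geminal dialkylation with loss of aromaticity, and incomplete second alkylation. The fallback brings in the prenyl groups by aromatic Claisen rearrangement. It sets out from 1 and comes back at 5, replacing steps 1 and 2.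
- Selective 4-O-methylation of 1 (MeI, K2CO3, acetone) should give 2,6-dihydroxy-4-methoxybenzaldehyde F5.
- O-Alkylation of both phenols with 3-chloro-3-methylbut-1-yne (DBU, CuCl2 cat., MeCN, 0 °C) should give 4-methoxy-2,6-bis[(2-methylbut-3-yn-2-yl)oxy]benzaldehyde F6.
- Semi-hydrogenation (H2, Pd on CaCO3 poisoned with Pb(OAc)2, quinoline, EtOAc) should give 4-methoxy-2,6-bis[(2-methylbut-3-en-2-yl)oxy]benzaldehyde F7.
- Heating in N,N-diethylaniline at about 130 °C should bring about two [3,3] shifts, each to the only free ortho carbon, and deliver 5.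

Step 4 (Mitsunobu etherification). The risks are slow coupling of two hindered partners and elimination or ionisation of the activated benzylic alcohol. The fallback forms the ether bond by alkylation with a benzylic bromide. It sets out from 6 and comes back at 8.
- Br2 in CH2Cl2 at −78 °C should add to 6 and give 1-(1,2-dibromoethyl)-4-(tert-butyldimethylsilyloxy)benzene F8.
- 5 and F8 with K2CO3 in acetone should give 8, the phenolate displacing the readily ionised benzylic bromide while the primary bromide stays.

**Further compounds**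
F1 | step 6 | 2-(1-hydroxyprop-2-yn-1-yl)-5-methoxy-4,6-bis(3-methylbut-2-en-1-yl)benzene-1,3-diol | C#CC(O)c1c(O)c(CC=C(C)C)c(OC)c(CC=C(C)C)c1O
F2 | step 6 | 1-[2,6-dihydroxy-4-methoxy-3,5-bis(3-methylbut-2-en-1-yl)phenyl]prop-2-yn-1-one | C#CC(=O)c1c(O)c(CC=C(C)C)c(OC)c(CC=C(C)C)c1O
F3 | step 6 | 5-hydroxy-7-methoxy-6,8-bis(3-methylbut-2-en-1-yl)-4H-chromen-4-one | COc1c(CC=C(C)C)c(O)c2c(c1CC=C(C)C)OC=CC2=O
F4 | step 6 | 5-(tert-butyldimethylsilyloxy)-7-methoxy-6,8-bis(3-methylbut-2-en-1-yl)-4H-chromen-4-one | COc1c(CC=C(C)C)c(O[Si](C)(C)C(C)(C)C)c2c(c1CC=C(C)C)OC=CC2=O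
F5 | step 1 | 2,6-dihydroxy-4-methoxybenzaldehyde | O=Cc1c(O)cc(OC)cc1O
F6 | step 1 | 4-methoxy-2,6-bis[(2-methylbut-3-yn-2-yl)oxy]benzaldehyde | O=Cc1c(OC(C)(C)C#C)cc(OC)cc1OC(C)(C)C#C
F7 | step 1 | 4-methoxy-2,6-bis[(2-methylbut-3-en-2-yl)oxy]benzaldehyde | O=Cc1c(OC(C)(C)C=C)cc(OC)cc1OC(C)(C)C=C
F8 | step 4 | 1-(1,2-dibromoethyl)-4-(tert-butyldimethylsilyloxy)benzene | BrCC(Br)c1ccc(O[Si](C)(C)C(C)(C)C)cc1
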